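**Plan**
- Retrosynthesis: the C3–CH2 link is opened as a C3=CH double bond (Knoevenagel) to 7-prenyloxindole and a formyl pyrazinone; the oxindole is then cut at N1–C7a and C3–C3a together.
- Enabling feature: N1 and C3 of lactam ring B sit on the adjacent carbons C7a and C3a of benzene ring A, the footprint of a benzyne. N1–C2–C3 is supplied as an oxanilate (nitrogen nucleophile, ester carbon electrophile), so ring B first appears as an isatin.
- Helpers: a chlorine at C4 (steers nitrogen to the aryne carbon next to the prenyl group), an N-(4-methoxyphenyl) group and the C3 ketone; all three are removed in steps 6–8.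
- Forward: prenylated ortho-silylaryl triflate (steps 1–3) and oxanilate (step 4) give ring B (step 5), then 7-prenyloxindole (steps 6–8); the pyrazinone aldehyde (steps 9–11) is joined by Knoevenagel condensation (step 12).
- Stereochemistry: the single stereocenter C3 (S) is set in the last step by catalyst-controlled asymmetric hydrogenation of the Z-alkylidene lactam; no base touches it afterwards.

Key step: step 5

Assumption: the sense of induction in step 13 is not predicted here; the BINAP antipode that gives 3S is fixed by a trial run.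

**Route**

Step 1
Reactants: 1 2-bromo-3-chlorophenol; 2 tert-butyl (2-methylbut-3-en-2-yl) carbonate
Product: 3 2-bromo-1-chloro-3-[(2-methylbut-3-en-2-yl)oxy]benzene
Conditions: Pd(PPh3)4 (2 mol %), THF, 0 °C
Reagents that add atoms: none
Why: Zerovalent palladium ionizes the tertiary allylic carbonate and the phenoxide attacks the more substituted allyl terminus under kinetic control (Tsuji–Trost O-allylation), which should give the 1,1-dimethylallyl ether while the aryl bromide stays untouched at 0 °C.

Step 2
Reactants: 3 2-bromo-1-chloro-3-[(2-methylbut-3-en-2-yl)oxy]benzene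
Product: 4 2-bromo-3-chloro-6-(3-methylbut-2-en-1-yl)phenol
Conditions: PhMe, 120 °C (sealed tube), BHT (cat.)
Reagents that add atoms: none
Why: Aromatic Claisen rearrangement ([3,3]) transfers the allyl unit with allylic inversion to the only free ortho carbon, so the 1,1-dimethylallyl ether should deliver the linear prenyl group at C6.

Step 3
Reactants: 4 2-bromo-3-chloro-6-(3-methylbut-2-en-1-yl)phenol
Product: 7 3-chloro-6-(3-methylbut-2-en-1-yl)-2-(trimethylsilyl)phenyl trifluoromethanesulfonate, via aryl trimethylsilyl ether 5 (not isolated), via lithium silylphenolate 6 (not isolated)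
Conditions: HMDS, THF, 65 °C; then n-BuLi, THF, −78 °C; then Tf2O, −78 °C to rt
Reagents that add atoms: hexamethyldisilazane C[Si](C)(C)N[Si](C)(C)C; trifluoromethanesulfonic anhydride O=S(=O)(OS(=O)(=O)C(F)(F)F)C(F)(F)F
Why: O-silylation, bromine–lithium exchange with retro-Brook 1,3-silyl migration from oxygen to the ortho carbon, and triflation of the phenoxide is the standard one-pot entry to ortho-silylaryl triflates, and the exchange is faster than deprotonation of the prenyl CH2 at −78 °C.

Step 4
Reactants: 8 4-methoxyaniline; 9 methyl chlorooxoacetate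
Product: 10 methyl 2-[(4-methoxyphenyl)amino]-2-oxoacetate
Conditions: Et3N, CH2Cl2, 0 °C
Reagents that add atoms: none
Why: N-acylation of the aniline by the acid chloride end of the oxalyl half-ester, which is far more reactive than its ester end.

Step 5
Reactants: 7 3-chloro-6-(3-methylbut-2-en-1-yl)-2-(trimethylsilyl)phenyl trifluoromethanesulfonate (1.5 equiv); 10 methyl 2-[(4-methoxyphenyl)amino]-2-oxoacetate
Product: 12 4-chloro-1-(4-methoxyphenyl)-7-(3-methylbut-2-en-1-yl)indoline-2,3-dione, via aryne 11 (not isolated)
Conditions: CsF (3 equiv), MeCN, 65 °C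
Reagents that add atoms: none
Why: Fluoride unmasks aryne 11; the cesium salt of anilide 10 adds through nitrogen to one aryne carbon and the aryl anion so formed attacks the neighbouring methyl ester carbonyl and expels methoxide, so that N1–C7a and C3–C3a arise in one flask. The closest known reaction type is the aryne annulation of methyl 2-oxo-2-(arylamino)acetates to N-aryl isatins. Ring B closes by a 5-exo-trig acyl substitution, while the N–aryl bond is the intermolecular step. No stereocenter is formed, because C3 is a ketone at this stage. The step needs nitrogen on the aryne carbon next to the prenyl group: the chlorine at the future C4 distorts the aryne so that the carbon meta to chlorine is the flatter, more electrophilic terminus and the developing aryl anion sits ortho to chlorine, which should override the modest steric bias of the neighbouring prenyl CH2. N- over O-arylation and ester over amide attack follow from the five-membered closure being the only unstrained one.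

Step 6
Reactants: 12 4-chloro-1-(4-methoxyphenyl)-7-(3-methylbut-2-en-1-yl)indoline-2,3-dione
Product: 13 4-chloro-7-(3-methylbut-2-en-1-yl)indoline-2,3-dione
Conditions: (NH4)2Ce(NO3)6 (3 equiv), MeCN/H2O, 0 °C
Reagents that add atoms: none
Why: Oxidative N-dearylation of a para-methoxyphenyl amide by single-electron oxidation with tetravalent cerium and hydrolysis of the quinone iminium, as used for N-aryl lactams; ketone, aryl chloride and trisubstituted alkene should survive at 0 °C.

Step 7
Reactants: 13 4-chloro-7-(3-methylbut-2-en-1-yl)indoline-2,3-dione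
Product: 15 4-chloro-7-(3-methylbut-2-en-1-yl)indolin-2-one, via hydrazone 14 (not isolated)
Conditions: N2H4·H2O (excess, neat), 130 °C, argon
Reagents that add atoms: none
Why: Wolff–Kishner reduction of the C3 ketone through hydrazone 14, which for isatins runs in hot hydrazine hydrate without added base because the adjacent lactam acidifies C3–H; the amide carbonyl forms no hydrazone.

Step 8
Reactants: 15 4-chloro-7-(3-methylbut-2-en-1-yl)indolin-2-one
Product: 16 7-(3-methylbut-2-en-1-yl)indolin-2-one
Conditions: PdCl2(dppf) (5 mol %), NaBH4, TMEDA, THF, rt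
Reagents that add atoms: none
Why: Palladium-catalysed hydrodechlorination (oxidative addition of the aryl chloride, hydride transfer from borohydride, reductive elimination) at room temperature should remove the helper chlorine without touching the lactam or the trisubstituted alkene.

Step 9
Reactants: 17 2,5-dichloro-3-methylpyrazine
Product: 18 2-chloro-5-methoxy-3-methylpyrazine
Conditions: NaOMe (1.05 equiv), MeOH, 0 °C to rt
Reagents that add atoms: sodium methoxide C[O-].[Na+]
Why: Nucleophilic aromatic substitution at C5, the less hindered chloride whose Meisenheimer adduct places charge on N4, C6 and the chlorine-bearing C2 and not on the methyl-bearing C3; the methoxy group then deactivates the ring against a second substitution.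

Step 10
Reactants: 18 2-chloro-5-methoxy-3-methylpyrazine
Product: 19 2-(tert-butoxy)-5-methoxy-3-methylpyrazine
Conditions: KOtBu (1.5 equiv), THF, 65 °C
Reagents that add atoms: potassium tert-butoxide CC(C)(C)[O-].[K+]
Why: A second nucleophilic aromatic substitution at the remaining 2-chloro position (alpha to N1) installs an acid-labile, non-enolisable mask of the pyrazinone oxygen.

Step 11
Reactants: 19 2-(tert-butoxy)-5-methoxy-3-methylpyrazine
Product: 22 3-methoxy-5-methyl-6-oxo-1,6-dihydropyrazine-2-carbaldehyde, via pyrazinylmagnesium chloride 20 (not isolated), via tert-butoxy aldehyde 21 (not isolated)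
Conditions: TMPMgCl·LiCl (1.3 equiv), THF, 25 °C; DMF, 0 °C to rt; then 2 M HCl, THF, rt
Reagents that add atoms: N,N-dimethylformamide CN(C)C=O
Why: Directed ortho-magnesiation of the only ring C–H (ortho to methoxy, alpha to N1) with the hindered amide base, formylation with DMF, and an acidic work-up that hydrolyses the hemiaminal and cleaves the tert-butyl imidate ether to the pyrazinone.

Step 12
Reactants: 16 7-(3-methylbut-2-en-1-yl)indolin-2-one; 22 3-methoxy-5-methyl-6-oxo-1,6-dihydropyrazine-2-carbaldehyde
Product: 23 (3Z)-3-[(3-methoxy-5-methyl-6-oxo-1,6-dihydropyrazin-2-yl)methylidene]-7-(3-methylbut-2-en-1-yl)indolin-2-one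
Conditions: piperidine (0.2 equiv), AcOH (0.2 equiv), EtOH, 78 °C
Reagents that add atoms: none
Why: Knoevenagel condensation of the acidic C3 methylene of the oxindole with the aldehyde under amine catalysis; the pyrazinone N–H can hydrogen-bond to the lactam carbonyl, which should make the Z isomer the thermodynamic product.

Step 13
Reactants: 23 (3Z)-3-[(3-methoxy-5-methyl-6-oxo-1,6-dihydropyrazin-2-yl)methylidene]-7-(3-methylbut-2-en-1-yl)indolin-2-one
Product: 24 (3S)-3-[(3-methoxy-5-methyl-6-oxo-1,6-dihydropyrazin-2-yl)methyl]-7-(3-methylbut-2-en-1-yl)indolin-2-one (astepyrazinol B)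
Conditions: Ru(OAc)2(BINAP) (2 mol %, the antipode that gives 3S), H2 (50 atm), MeOH/CH2Cl2, 50 °C
Reagents that add atoms: none
Why: Asymmetric hydrogenation of an exocyclic alpha-alkylidene lactam with a chiral bisphosphine ruthenium dicarboxylate sets C3 by catalyst-controlled delivery of H2 to one face of the single Z alkene, while the isolated trisubstituted prenyl alkene has no coordinating group and should stay inert; the neutral medium keeps the acidic C3–H configuration.

**Compound list**
1 | 2-bromo-3-chlorophenol | Oc1cccc(Cl)c1Br | starting material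
2 | tert-butyl (2-methylbut-3-en-2-yl) carbonate | C=CC(C)(C)OC(=O)OC(C)(C)C | starting material
3 | 2-bromo-1-chloro-3-[(2-methylbut-3-en-2-yl)oxy]benzene | C=CC(C)(C)Oc1cccc(Cl)c1Br | intermediate
4 | 2-bromo-3-chloro-6-(3-methylbut-2-en-1-yl)phenol | CC(C)=CCc1ccc(Cl)c(Br)c1O | intermediate
5 | [2-bromo-3-chloro-6-(3-methylbut-2-en-1-yl)phenoxy]trimethylsilane | CC(C)=CCc1ccc(Cl)c(Br)c1O[Si](C)(C)C | intermediate
6 | lithium 3-chloro-6-(3-methylbut-2-en-1-yl)-2-(trimethylsilyl)phenolate | CC(C)=CCc1ccc(Cl)c([Si](C)(C)C)c1[O-].[Li+] | intermediate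
7 | 3-chloro-6-(3-methylbut-2-en-1-yl)-2-(trimethylsilyl)phenyl trifluoromethanesulfonate | CC(C)=CCc1ccc(Cl)c([Si](C)(C)C)c1OS(=O)(=O)C(F)(F)F | intermediate
8 | 4-methoxyaniline | COc1ccc(N)cc1 | starting material
9 | methyl chlorooxoacetate | COC(=O)C(Cl)=O | starting material
10 | methyl 2-[(4-methoxyphenyl)amino]-2-oxoacetate | COC(=O)C(=O)Nc1ccc(OC)cc1 | intermediate
11 | 3-chloro-6-(3-methylbut-2-en-1-yl)benzyne | CC(C)=CCC1=CC=C(Cl)C#C1 | intermediate
12 | 4-chloro-1-(4-methoxyphenyl)-7-(3-methylbut-2-en-1-yl)indoline-2,3-dione | COc1ccc(cc1)N1C(=O)C(=O)c2c(Cl)ccc(CC=C(C)C)c21 | intermediate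
13 | 4-chloro-7-(3-methylbut-2-en-1-yl)indoline-2,3-dione | O=C1Nc2c(CC=C(C)C)ccc(Cl)c2C1=O | intermediate
14 | 4-chloro-3-hydrazinylidene-7-(3-methylbut-2-en-1-yl)indolin-2-one | NN=C1C(=O)Nc2c(CC=C(C)C)ccc(Cl)c21 | intermediate
15 | 4-chloro-7-(3-methylbut-2-en-1-yl)indolin-2-one | O=C1Cc2c(Cl)ccc(CC=C(C)C)c2N1 | intermediate
16 | 7-(3-methylbut-2-en-1-yl)indolin-2-one | O=C1Cc2cccc(CC=C(C)C)c2N1 | intermediate
17 | 2,5-dichloro-3-methylpyrazine | Cc1nc(Cl)cnc1Cl | starting material
18 | 2-chloro-5-methoxy-3-methylpyrazine | COc1cnc(Cl)c(C)n1 | intermediate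
19 | 2-(tert-butoxy)-5-methoxy-3-methylpyrazine | COc1cnc(OC(C)(C)C)c(C)n1 | intermediate
20 | [5-(tert-butoxy)-3-methoxy-6-methylpyrazin-2-yl]magnesium chloride | COc1nc(C)c(OC(C)(C)C)nc1[Mg]Cl | intermediate
21 | 6-(tert-butoxy)-3-methoxy-5-methylpyrazine-2-carbaldehyde | COc1nc(C)c(OC(C)(C)C)nc1C=O | intermediate
22 | 3-methoxy-5-methyl-6-oxo-1,6-dihydropyrazine-2-carbaldehyde | COc1nc(C)c(=O)[nH]c1C=O | intermediate
23 | (3Z)-3-[(3-methoxy-5-methyl-6-oxo-1,6-dihydropyrazin-2-yl)methylidene]-7-(3-methylbut-2-en-1-yl)indolin-2-one | COc1nc(C)c(=O)[nH]c1/C=C1\C(=O)Nc2c(CC=C(C)C)cccc21 | intermediate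
24 | (3S)-3-[(3-methoxy-5-methyl-6-oxo-1,6-dihydropyrazin-2-yl)methyl]-7-(3-methylbut-2-en-1-yl)indolin-2-one (astepyrazinol B) | COc1nc(C)c(=O)[nH]c1C[C@@H]1C(=O)Nc2c(CC=C(C)C)cccc21 | target

**Step count and risks**
Total: 13 steps. Longest linear sequence: 9 steps (1, 2, 3, 5, 6, 7, 8, 12, 13).

Steps most likely to fail:

Step 5. The hindered amide anion may add at the wrong aryne terminus (next to chlorine) because of the prenyl CH2, or the aryl anion may be protonated before it closes the ring, so that only N-arylation occurs. Fallback, from 7 back to 15: aryne amination of 7 with the small nucleophile 4-methoxybenzylamine (CsF, MeCN) should give 5-chloro-N-(4-methoxybenzyl)-2-(3-methylbut-2-en-1-yl)aniline F1 under the same chlorine control. Acylation with chloroacetyl chloride and Et3N gives 2-chloro-N-[5-chloro-2-(3-methylbut-2-en-1-yl)phenyl]-N-(4-methoxybenzyl)acetamide F2. Palladium-catalysed C–H cyclization of the alpha-chloroacetanilide (Pd(OAc)2, 2-(di-tert-butylphosphino)biphenyl, Et3N, PhMe, 80 °C) at the only free ortho carbon gives 4-chloro-1-(4-methoxybenzyl)-7-(3-methylbut-2-en-1-yl)indolin-2-one F3. Oxidative debenzylation with (NH4)2Ce(NO3)6 then rejoins the route at 15. The two ring bonds are then made in separate operations.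

Step 13. Facial discrimination on the hydrogen-bonded, donor-substituted alkene may be poor, or turnover may be slow. Fallback, from 23 back to 24: conjugate reduction of 23 with NaBH4 (MeOH/THF, 0 °C) gives racemic 3-[(3-methoxy-5-methyl-6-oxo-1,6-dihydropyrazin-2-yl)methyl]-7-(3-methylbut-2-en-1-yl)indolin-2-one F4. Preparative chromatography on a chiral stationary phase gives 24 and the (3R)-enantiomer F5, which is racemised back to F4 with Et3N in MeOH through the acidic C3–H and recycled.

Step 11. Metalation may occur at the 3-methyl group (lateral) instead of the ring C–H, or the electron-rich ring may magnesiate sluggishly. Fallback, from 19 back to 20: electrophilic bromination of 19 with N-bromosuccinimide (MeCN, NaHCO3) at the only ring C–H gives 2-bromo-5-(tert-butoxy)-3-methoxy-6-methylpyrazine F6. Bromine–magnesium exchange with iPrMgCl·LiCl (THF, −20 °C) then gives 20 with the site fixed, and step 11 continues with DMF and acid.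

**Further compounds**
F1 | step 5 | 5-chloro-N-(4-methoxybenzyl)-2-(3-methylbut-2-en-1-yl)aniline | COc1ccc(CNc2cc(Cl)ccc2CC=C(C)C)cc1
F2 | step 5 | 2-chloro-N-[5-chloro-2-(3-methylbut-2-en-1-yl)phenyl]-N-(4-methoxybenzyl)acetamide | COc1ccc(CN(C(=O)CCl)c2cc(Cl)ccc2CC=C(C)C)cc1
F3 | step 5 | 4-chloro-1-(4-methoxybenzyl)-7-(3-methylbut-2-en-1-yl)indolin-2-one | COc1ccc(CN2C(=O)Cc3c(Cl)ccc(CC=C(C)C)c32)cc1
F4 | step 13 | racemic 3-[(3-methoxy-5-methyl-6-oxo-1,6-dihydropyrazin-2-yl)methyl]-7-(3-methylbut-2-en-1-yl)indolin-2-one | COc1nc(C)c(=O)[nH]c1CC1C(=O)Nc2c(CC=C(C)C)cccc21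
F5 | step 13 | (3R)-3-[(3-methoxy-5-methyl-6-oxo-1,6-dihydropyrazin-2-yl)methyl]-7-(3-methylbut-2-en-1-yl)indolin-2-one | COc1nc(C)c(=O)[nH]c1C[C@H]1C(=O)Nc2c(CC=C(C)C)cccc21
F6 | step 11 | 2-bromo-5-(tert-butoxy)-3-methoxy-6-methylpyrazine | COc1nc(C)c(OC(C)(C)C)nc1Br
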